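**Retrosynthetic overview**
- Tetronic acid ring (the only ring built, closed last): Dieckmann cyclisation of an (R)-α-propanoyloxy methyl ester.
- CH2–C(sp2) bond next to the stereocentre: new nickel-catalysed reductive coupling of a (Z)-alkenyl iodide with methyl (R)-glycidate; the chiral pool supplies the stereocentre.
- (Z)-alkenyl iodide: iodo-Wittig olefination of an aldehyde obtained by oxidation of the chain alcohol.
- (E)-alkene and chain: 9-BBN hydroboration of a vinyl bis-furan, then B-alkyl Suzuki coupling with (E)-5-iodo-4-methylpent-4-en-1-ol (carboalumination of pent-4-yn-1-ol).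
- Bis-furan: 3-furyllithium plus 4-bromofuran-2-carbaldehyde, deoxygenation, vinylation; both furan rings are bought intact.

Assumption: the SMILES is read as (5R) at the lactone carbon, Z for the alkene nearer the lactone and E for the distal one; 3-bromofuran, 4-bromofuran-2-carbaldehyde, pent-4-yn-1-ol and methyl (R)-glycidate are taken as commercial.

**Route**

Step 1
Reactants: 1 3-bromofuran; 2 4-bromofuran-2-carbaldehyde
Product: 4 rac-(4-bromofuran-2-yl)(furan-3-yl)methanol, via furan-3-yllithium 3 (not isolated)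
Conditions: 1, n-BuLi (1.05 equiv), THF, −78 °C, 30 min; then 2, −78 °C, 1 h; H2O quench
Reagents that add atoms: none
Why: Bromine–lithium exchange gives 3-furyllithium, which is stable at −78 °C and adds to the aldehyde (organolithium 1,2-addition) much faster than it exchanges with the ring bromide; the carbinol centre is racemic and is removed in step 2.

Step 2
Reactants: 4 rac-(4-bromofuran-2-yl)(furan-3-yl)methanol
Product: 5 4-bromo-2-(furan-3-ylmethyl)furan
Conditions: Et3SiH (3 equiv), CF3CO2H (5 equiv, slow addition), CH2Cl2, −20 → 0 °C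
Reagents that add atoms: none
Why: Ionic hydrogenation, in which the bis-furyl-stabilised carbocation is trapped by silane hydride faster than it alkylates another furan at low temperature, the ring bromide further lowering furan nucleophilicity.

Step 3
Reactants: 5 4-bromo-2-(furan-3-ylmethyl)furan
Product: 6 4-ethenyl-2-(furan-3-ylmethyl)furan
Conditions: tributyl(vinyl)stannane (1.2 equiv), Pd(PPh3)4 (5 mol%), BHT (cat.), toluene, 100 °C
Reagents that add atoms: tributyl(vinyl)stannane, C=C[Sn](CCCC)(CCCC)CCCC
Why: Stille cross-coupling of the heteroaryl bromide under neutral conditions that spare the acid-sensitive difurylmethane.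

Step 4
Reactants: 7 pent-4-yn-1-ol
Product: 9 (4E)-5-iodo-4-methylpent-4-en-1-ol, via alkenylalane 8 (not isolated)
Conditions: Me3Al (3 equiv), Cp2ZrCl2 (0.25 equiv), CH2Cl2, 0 °C → rt; then I2 (1.2 equiv), THF, −30 → 0 °C; H2O quench
Reagents that add atoms: trimethylaluminium, C[Al](C)C; iodine, II
Why: Negishi zirconium-catalysed carboalumination adds methyl and aluminium syn across the alkyne with aluminium on the terminal carbon, and iodinolysis with retention fixes the E trisubstituted alkene.

Step 5
Reactants: 6 4-ethenyl-2-(furan-3-ylmethyl)furan; 9 (4E)-5-iodo-4-methylpent-4-en-1-ol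
Product: 11 (4E)-7-[5-(furan-3-ylmethyl)furan-3-yl]-4-methylhept-4-en-1-ol, via B-alkyl-9-BBN borane 10 (not isolated)
Conditions: 6, 9-BBN (1.05 equiv), THF, 0 °C → rt; then 9, PdCl2(dppf) (5 mol%), AsPh3 (5 mol%), Cs2CO3 (2 equiv), DMF/H2O, rt
Reagents that add atoms: none
Why: 9-BBN hydroborates only the vinyl group at its terminal carbon, and B-alkyl Suzuki–Miyaura coupling with the alkenyl iodide proceeds with retention of the E geometry and tolerates the free alcohol.

Step 6
Reactants: 11 (4E)-7-[5-(furan-3-ylmethyl)furan-3-yl]-4-methylhept-4-en-1-ol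
Product: 12 (4E)-7-[5-(furan-3-ylmethyl)furan-3-yl]-4-methylhept-4-enal
Conditions: Dess–Martin periodinane (1.2 equiv), NaHCO3 (3 equiv), CH2Cl2, 0 °C → rt
Reagents that add atoms: none
Why: Buffered Dess–Martin oxidation takes the primary alcohol to the aldehyde without touching the furans or the trisubstituted alkene.

Step 7
Reactants: 12 (4E)-7-[5-(furan-3-ylmethyl)furan-3-yl]-4-methylhept-4-enal
Product: 13 2-(furan-3-ylmethyl)-4-[(3E,7Z)-8-iodo-4-methylnona-3,7-dien-1-yl]furan
Conditions: EtPPh3I, n-BuLi, THF, 0 °C → rt; I2, −78 °C; NaN(SiMe3)2, −20 °C; then 12, −78 → −20 °C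
Reagents that add atoms: ethyltriphenylphosphonium iodide, CC[P+](c1ccccc1)(c1ccccc1)c1ccccc1.[I-]; iodine, II
Why: Stork–Zhao-type Wittig olefination with the α-iodo ylide Ph3P=C(I)CH3, whose kinetic cis-selective oxaphosphetane formation places iodine cis to the chain and so gives the Z alkenyl iodide (typically about 10:1, minor isomer removed by chromatography).

Step 8
Reactants: 13 2-(furan-3-ylmethyl)-4-[(3E,7Z)-8-iodo-4-methylnona-3,7-dien-1-yl]furan; 14 methyl (2R)-oxirane-2-carboxylate (methyl (R)-glycidate)
Product: 16 methyl (2R,4Z,8E)-11-[5-(furan-3-ylmethyl)furan-3-yl]-2-hydroxy-4,8-dimethylundeca-4,8-dienoate, via iodohydrin 15 (not isolated)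
Conditions: NiI2 (10 mol%), 4,4'-di-tert-butyl-2,2'-bipyridine (10 mol%), NaI (25 mol%), Et3N·HCl (1.2 equiv), Zn dust (2 equiv), 14 (2 equiv), DMPU, 25 °C
Reagents that add atoms: none
Why: Proposed new method: nickel/iodide co-catalysed reductive cross-electrophile coupling extended to an enantiopure glycidic ester and a trisubstituted (Z)-alkenyl iodide; iodide with Et3N·HCl opens 14 at the unhindered C3 to iodohydrin 15, zerovalent nickel–bipyridine inserts into the C–I bond of 13 with retention of the Z geometry, the alkenyl(divalent nickel) iodide captures the primary radical made by iodine-atom abstraction from 15, and reductive elimination from trivalent nickel forges the C(sp2)–C(sp3) bond while Zn turns the catalyst over; the C2–O and C2–H bonds of the glycidate are never broken, so the (R) centre is carried unchanged into what becomes C5 of the lactone; closest known reaction type: nickel/iodide co-catalysed reductive coupling of simple terminal epoxides with aryl halides.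

Step 9
Reactants: 16 methyl (2R,4Z,8E)-11-[5-(furan-3-ylmethyl)furan-3-yl]-2-hydroxy-4,8-dimethylundeca-4,8-dienoate
Product: 17 methyl (2R,4Z,8E)-11-[5-(furan-3-ylmethyl)furan-3-yl]-4,8-dimethyl-2-(propanoyloxy)undeca-4,8-dienoate
Conditions: (EtCO)2O (1.5 equiv), Et3N (2 equiv), DMAP (5 mol%), CH2Cl2, 0 °C
Reagents that add atoms: propanoic anhydride, CCC(=O)OC(=O)CC
Why: DMAP-catalysed acylation of the secondary alcohol under conditions too mild to deprotonate the α-stereocentre.

Step 10
Reactants: 17 methyl (2R,4Z,8E)-11-[5-(furan-3-ylmethyl)furan-3-yl]-4,8-dimethyl-2-(propanoyloxy)undeca-4,8-dienoate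
Product: 18 (5R)-5-{(2Z,6E)-9-[5-(furan-3-ylmethyl)furan-3-yl]-2,6-dimethylnona-2,6-dien-1-yl}-4-hydroxy-3-methylfuran-2(5H)-one
Conditions: LiN(SiMe3)2 (2.2 equiv), THF, −78 → −20 °C; then 1 M HCl, 0 °C (pH 3)
Reagents that add atoms: none
Why: Dieckmann (intramolecular Claisen) condensation in which the propanoate enolate attacks the methyl ester 5-exo-trig and expels methoxide to close the 3-methyltetronic acid; at low temperature the amide base removes the propanoate CH2 proton in preference to the hindered C–H at the stereocentre, so C5 stays (R).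

**Compound list**

1 | 3-bromofuran | Brc1ccoc1 | starting material
2 | 4-bromofuran-2-carbaldehyde | O=Cc1cc(Br)co1 | starting material
3 | furan-3-yllithium | [Li]c1ccoc1 | intermediate
4 | rac-(4-bromofuran-2-yl)(furan-3-yl)methanol | OC(c1ccoc1)c1cc(Br)co1 | intermediate
5 | 4-bromo-2-(furan-3-ylmethyl)furan | Brc1coc(Cc2ccoc2)c1 | intermediate
6 | 4-ethenyl-2-(furan-3-ylmethyl)furan | C=Cc1coc(Cc2ccoc2)c1 | intermediate
7 | pent-4-yn-1-ol | OCCCC#C | starting material
8 | dimethyl{(1E)-5-[(dimethylalumanyl)oxy]-2-methylpent-1-en-1-yl}alumane (aluminium cis to the methyl group) | C[Al](C)/C=C(\C)CCCO[Al](C)C | intermediate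
9 | (4E)-5-iodo-4-methylpent-4-en-1-ol | OCCC/C(C)=C/I | intermediate
10 | 9-{2-[5-(furan-3-ylmethyl)furan-3-yl]ethyl}-9-borabicyclo[3.3.1]nonane | C(Cc1coc(Cc2ccoc2)c1)B1C2CCCC1CCC2 | intermediate
11 | (4E)-7-[5-(furan-3-ylmethyl)furan-3-yl]-4-methylhept-4-en-1-ol | OCCC/C(C)=C/CCc1coc(Cc2ccoc2)c1 | intermediate
12 | (4E)-7-[5-(furan-3-ylmethyl)furan-3-yl]-4-methylhept-4-enal | O=CCC/C(C)=C/CCc1coc(Cc2ccoc2)c1 | intermediate
13 | 2-(furan-3-ylmethyl)-4-[(3E,7Z)-8-iodo-4-methylnona-3,7-dien-1-yl]furan (iodine cis to the chain) | C/C(I)=C/CC/C(C)=C/CCc1coc(Cc2ccoc2)c1 | intermediate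
14 | methyl (2R)-oxirane-2-carboxylate | COC(=O)[C@@H]1OC1 | starting material
15 | methyl (2S)-2-hydroxy-3-iodopropanoate (same spatial arrangement as 14; the descriptor changes because CH2I outranks CO2Me) | COC(=O)[C@@H](CI)O | intermediate
16 | methyl (2R,4Z,8E)-11-[5-(furan-3-ylmethyl)furan-3-yl]-2-hydroxy-4,8-dimethylundeca-4,8-dienoate | COC(=O)[C@@H](C/C(C)=C\CC/C(C)=C/CCc1coc(Cc2ccoc2)c1)O | intermediate
17 | methyl (2R,4Z,8E)-11-[5-(furan-3-ylmethyl)furan-3-yl]-4,8-dimethyl-2-(propanoyloxy)undeca-4,8-dienoate | COC(=O)[C@@H](C/C(C)=C\CC/C(C)=C/CCc1coc(Cc2ccoc2)c1)OC(=O)CC | intermediate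
18 | (5R)-5-{(2Z,6E)-9-[5-(furan-3-ylmethyl)furan-3-yl]-2,6-dimethylnona-2,6-dien-1-yl}-4-hydroxy-3-methylfuran-2(5H)-one | CC1=C(O)[C@@H](C/C(C)=C\CC/C(C)=C/CCc2coc(Cc3ccoc3)c2)OC1=O | target

**Step count and risk**

Total step count: 10.
Longest linear sequence: 9 steps (1 → 18 through steps 1, 2, 3, 5, 6, 7, 8, 9, 10); the pent-4-yn-1-ol branch adds step 4.

Three steps most likely to fail:

Step 8 (proposed new nickel coupling) is the most likely to fail. The likely failure modes are:
- slow oxidative addition to the hindered trisubstituted iodide, with homocoupling or reduction of 13;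
- zinc-induced loss of 15 to methyl acrylate;
- minor opening of 14 at C2, which would erode regio- and enantiopurity (checked by chiral HPLC on 16).

The fallback is known polar chemistry; it sets out from 13 and comes back to the route at 16. Iodine–lithium exchange on 13 (t-BuLi, 2.1 equiv, Et2O, −78 °C) gives with retention [(2E,6E)-9-[5-(furan-3-ylmethyl)furan-3-yl]-6-methylnona-2,6-dien-2-yl]lithium F1; lithium stays cis to the chain, and the descriptor reads 2E only because lithium ranks below carbon. Transmetalation with MgBr2·OEt2 gives (2Z,6E)-9-[5-(furan-3-ylmethyl)furan-3-yl]-6-methylnona-2,6-dien-2-ylmagnesium bromide F2. This opens 14 at C3 under CuI catalysis (10 mol%, THF, −40 °C), the established organocuprate opening of glycidic esters to α-hydroxy esters, and delivers 16 with the C2 centre untouched.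

Step 7 (iodo-Wittig olefination) is second. Yields are often modest, and the E isomer, the des-iodo alkene and the diiodoalkene are common side products. The fallback sets out from 12 and comes back at 13. Ramirez dibromo-olefination (CBr4, PPh3, Et3N, CH2Cl2, 0 °C) gives 4-[(3E)-8,8-dibromo-4-methylocta-3,7-dien-1-yl]-2-(furan-3-ylmethyl)furan F3. Trans-selective Negishi monomethylation (Me2Zn, PdCl2(DPEphos), THF, 0 °C) replaces only the bromine trans to the chain and gives 4-[(3E,7Z)-8-bromo-4-methylnona-3,7-dien-1-yl]-2-(furan-3-ylmethyl)furan F4. Copper-catalysed halogen exchange with retention (CuI, NaI, trans-N,N'-dimethylcyclohexane-1,2-diamine, dioxane, 110 °C) returns 13.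

Step 2 (ionic deoxygenation) is third. The furyl-stabilised cation may alkylate a furan and oligomerise under acid. The fallback avoids any carbocation; it sets out from 2 and comes back at 5. Condensation of 2 with 4-methylbenzenesulfonohydrazide (MeOH, rt) gives N'-[(E)-(4-bromofuran-2-yl)methylidene]-4-methylbenzenesulfonohydrazide F5. Metal-free Barluenga–Valdés reductive coupling with furan-3-ylboronic acid (K2CO3, dioxane, 110 °C) gives 5 directly; with no palladium present the ring bromide is untouched.

**Further compounds**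

F1 | step 8 | [(2E,6E)-9-[5-(furan-3-ylmethyl)furan-3-yl]-6-methylnona-2,6-dien-2-yl]lithium | C/C([Li])=C/CC/C(C)=C/CCc1coc(Cc2ccoc2)c1
F2 | step 8 | (2Z,6E)-9-[5-(furan-3-ylmethyl)furan-3-yl]-6-methylnona-2,6-dien-2-ylmagnesium bromide | C/C([Mg]Br)=C/CC/C(C)=C/CCc1coc(Cc2ccoc2)c1
F3 | step 7 | 4-[(3E)-8,8-dibromo-4-methylocta-3,7-dien-1-yl]-2-(furan-3-ylmethyl)furan | BrC(Br)=CCC/C(C)=C/CCc1coc(Cc2ccoc2)c1
F4 | step 7 | 4-[(3E,7Z)-8-bromo-4-methylnona-3,7-dien-1-yl]-2-(furan-3-ylmethyl)furan | C/C(Br)=C/CC/C(C)=C/CCc1coc(Cc2ccoc2)c1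
F5 | step 2 | N'-[(E)-(4-bromofuran-2-yl)methylidene]-4-methylbenzenesulfonohydrazide | Cc1ccc(cc1)S(=O)(=O)N/N=C/c1cc(Br)co1
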